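Assumption: the target SMILES has no stereodescriptor (there is no stereocentre and the sense of the 6–8'' biaryl axis is not specified), so the compound is made without control of that axis, as the racemate.

**Retrosynthetic overview**
- Last step: chelation-controlled cleavage of the two peri (5- and 5''-) methyl ethers of a 5,7,5''-trimethyl ether; the 7-OMe is carried from the first building block.
- Key disconnection: both pyranone rings (rings C) are cut at O1–C2 (C–O) and C4–C4a, back to a biaryl triol plus an arylpropiolate. Which oxygen is vinylated fixes the 6- versus 8''-linkage, and each ring of the triol is locally symmetric, so no isomer choice arises.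
- The biaryl triol comes from a p-quinol by reductive aromatisation; the quinol comes from addition of a 2,6-dioxygenated aryllithium to 2,6-dimethoxy-1,4-benzoquinone.
- Ring order: the two A rings first (as the biaryl), then both C rings in one flask; the B rings arrive with the propiolate.

**Step 1**
Reactants: 1 5-methoxybenzene-1,3-diol
Product: 2 1-methoxy-3,5-bis(methoxymethoxy)benzene
Conditions: MOMCl (2.6 equiv), iPr2NEt (3 equiv), CH2Cl2, 0 °C to rt
Reagents that add atoms: chloromethyl methyl ether (MOMCl), COCCl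
Why: Base-mediated O-alkylation (MOM protection) of both phenols; the two acetal groups later direct lithiation to the carbon between them.

**Step 2**
Reactants: 2 1-methoxy-3,5-bis(methoxymethoxy)benzene; 3 2,6-dimethoxy-1,4-benzoquinone
Product: 5 4-hydroxy-3,5-dimethoxy-4-[4-methoxy-2,6-bis(methoxymethoxy)phenyl]cyclohexa-2,5-dien-1-one, via aryllithium 4 (not isolated)
Conditions: n-BuLi (1.05 equiv), THF, 0 °C, 1 h; then added to 3 (1.2 equiv) in THF, −78 to −30 °C; aq. NH4Cl
Reagents that add atoms: none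
Why: Directed ortho-metalation between the two OMOM groups, then 1,2-addition to the quinone carbonyl flanked by the methoxy-bearing carbons (the other carbonyl is a doubly vinylogous ester and much less electrophilic, and the methoxy oxygens chelate lithium); the carbinol carbon carries two identical ring arms and is not a stereocentre.

**Step 3**
Reactants: 5 4-hydroxy-3,5-dimethoxy-4-[4-methoxy-2,6-bis(methoxymethoxy)phenyl]cyclohexa-2,5-dien-1-one
Product: 7 2-(4-hydroxy-2,6-dimethoxyphenyl)-5-methoxybenzene-1,3-diol, via bis-MOM biaryl phenol 6 (not isolated)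
Conditions: Zn dust (6 equiv), AcOH/THF, 25 °C; filter; then 3 M HCl in MeOH, 45 °C
Reagents that add atoms: none
Why: Reductive aromatisation of a p-quinol (two-electron reduction of the γ-hydroxy dienone expels hydroxide and gives the phenol), followed by acid-catalysed acetal exchange that removes both MOM groups; both rings of 7 are locally symmetric, so 7 is achiral.

**Step 4**
Reactants: 8 1-(benzyloxy)-4-iodobenzene; 9 methyl prop-2-ynoate
Product: 10 methyl 3-[4-(benzyloxy)phenyl]prop-2-ynoate
Conditions: PdCl2(PPh3)2 (2 mol%), CuI (4 mol%), K2CO3 (2 equiv), THF, 65 °C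
Reagents that add atoms: none
Why: Sonogashira coupling of an aryl iodide with a terminal alkyne; the carbonate base avoids amine conjugate addition to the propiolate.

**Step 5**
Reactants: 7 2-(4-hydroxy-2,6-dimethoxyphenyl)-5-methoxybenzene-1,3-diol; 10 methyl 3-[4-(benzyloxy)phenyl]prop-2-ynoate
Product: 13 7-hydroxy-8-[2-(4-hydroxyphenyl)-5,7-dimethoxy-4-oxo-4H-chromen-6-yl]-2-(4-hydroxyphenyl)-5-methoxy-4H-chromen-4-one, via tris(vinyl ether) 11 (not isolated), via vinyl ether biflavone 12 (not isolated)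
Conditions: 10 (3.3 equiv), Cs2CO3 (0.5 equiv), MeCN, 80 °C, Ar; evaporate; P2O5/MeSO3H (1:10 w/w), C6HMe5 (15 equiv), 45 °C; then H2O, 70 °C
Reagents that add atoms: none
Why: Proposed new method: a one-flask base-then-acid double flavone annulation of an unprotected biaryl triol, in which the caesium phenoxides of 7 add through oxygen to the β-carbon of ynoate 10 (anti oxa-Michael addition to Z-β-aryloxycinnamates, so each new C–O bond decides which oxygen becomes O1 of a pyranone), P2O5/MeSO3H then drives a six-membered Friedel–Crafts acylation by each ester onto the adjacent electron-rich ring carbon (once on the dimethoxy ring, and only once on the resorcinol ring because the first closure leaves a protonated, deactivated 4-hydroxybenzopyrylium) while the benzyl ethers are transferred to C6HMe5, and the surplus vinyl ether on O-7'' is hydrolysed in the hot aqueous acid quench because a 7-hydroxyflavone is a good leaving group; the 6- and 8''-linkages follow from the local symmetry of the two rings of 7 and the axis forms as a racemate; closest known reaction type is the Ruhemann flavone synthesis (phenoxide addition to an arylpropiolate, then acid cyclisation) together with P2O5/MeSO3H chromone ring closures, not shown so far as a double annulation on a hindered biaryl polyphenol with in situ debenzylation and removal of a surplus vinyl ether.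

**Step 6**
Reactants: 13 7-hydroxy-8-[2-(4-hydroxyphenyl)-5,7-dimethoxy-4-oxo-4H-chromen-6-yl]-2-(4-hydroxyphenyl)-5-methoxy-4H-chromen-4-one
Product: 14 5,7-dihydroxy-8-[5-hydroxy-2-(4-hydroxyphenyl)-7-methoxy-4-oxo-4H-chromen-6-yl]-2-(4-hydroxyphenyl)-4H-chromen-4-one
Conditions: BCl3 (1 M in CH2Cl2, 8 equiv), CH2Cl2, −20 °C to rt; then MeOH, H2O
Reagents that add atoms: none
Why: Chelation-controlled demethylation: BCl3 bridges each C4 carbonyl and its peri 5-methoxy oxygen and cleaves only those two methyl ethers, leaving the non-chelated 7-OMe.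

**Compound list**
1 | 5-methoxybenzene-1,3-diol (5-methoxyresorcinol) | COc1cc(O)cc(O)c1 | starting material
2 | 1-methoxy-3,5-bis(methoxymethoxy)benzene | COCOc1cc(OC)cc(OCOC)c1 | intermediate
3 | 2,6-dimethoxy-1,4-benzoquinone | COC1=CC(=O)C=C(OC)C1=O | starting material
4 | [4-methoxy-2,6-bis(methoxymethoxy)phenyl]lithium | [Li]c1c(OCOC)cc(OC)cc1OCOC | intermediate
5 | 4-hydroxy-3,5-dimethoxy-4-[4-methoxy-2,6-bis(methoxymethoxy)phenyl]cyclohexa-2,5-dien-1-one (achiral) | COCOc1cc(OC)cc(OCOC)c1C1(O)C(OC)=CC(=O)C=C1OC | intermediate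
6 | 3,5-dimethoxy-4-[4-methoxy-2,6-bis(methoxymethoxy)phenyl]phenol | COCOc1cc(OC)cc(OCOC)c1-c1c(OC)cc(O)cc1OC | intermediate
7 | 2-(4-hydroxy-2,6-dimethoxyphenyl)-5-methoxybenzene-1,3-diol | COc1cc(O)c(-c2c(OC)cc(O)cc2OC)c(O)c1 | intermediate
8 | 1-(benzyloxy)-4-iodobenzene | Ic1ccc(OCc2ccccc2)cc1 | starting material
9 | methyl prop-2-ynoate (methyl propiolate) | COC(=O)C#C | starting material
10 | methyl 3-[4-(benzyloxy)phenyl]prop-2-ynoate | COC(=O)C#Cc1ccc(OCc2ccccc2)cc1 | intermediate
11 | tris-O-[(1Z)-1-(4-benzyloxyphenyl)-3-methoxy-3-oxoprop-1-en-1-yl] derivative of 7 (all three phenolic oxygens vinylated) | COc1cc(O/C(=C\C(=O)OC)c2ccc(OCc3ccccc3)cc2)c(-c2c(OC)cc(O/C(=C\C(=O)OC)c3ccc(OCc4ccccc4)cc3)cc2OC)c(O/C(=C\C(=O)OC)c2ccc(OCc3ccccc3)cc2)c1 | intermediate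
12 | 13 carrying a (1Z)-1-(4-hydroxyphenyl)-3-methoxy-3-oxoprop-1-en-1-yl group on O-7'' (racemic axis) | COc1cc2oc(-c3ccc(O)cc3)cc(=O)c2c(OC)c1-c1c(O/C(=C\C(=O)OC)c2ccc(O)cc2)cc(OC)c2c(=O)cc(-c3ccc(O)cc3)oc12 | intermediate
13 | 7-hydroxy-8-[2-(4-hydroxyphenyl)-5,7-dimethoxy-4-oxo-4H-chromen-6-yl]-2-(4-hydroxyphenyl)-5-methoxy-4H-chromen-4-one (racemic axis) | COc1cc2oc(-c3ccc(O)cc3)cc(=O)c2c(OC)c1-c1c(O)cc(OC)c2c(=O)cc(-c3ccc(O)cc3)oc12 | intermediate
14 | 5,7-dihydroxy-8-[5-hydroxy-2-(4-hydroxyphenyl)-7-methoxy-4-oxo-4H-chromen-6-yl]-2-(4-hydroxyphenyl)-4H-chromen-4-one (7-O-methylagathisflavone) | COc1cc2oc(-c3ccc(O)cc3)cc(=O)c2c(O)c1-c1c(O)cc(O)c2c(=O)cc(-c3ccc(O)cc3)oc12 | target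

**Totals**
Total step count: 6. Longest linear sequence: 5 steps (steps 1, 2, 3, 5, 6).

**Three steps most likely to fail**

Step 5 (the proposed new double annulation; risks are C- instead of O-attack by the phenoxides, C-benzylation during debenzylation, and incomplete hydrolysis of the surplus vinyl ether). The fallback uses known chemistry and sets out from 7. C-Acetylation ortho to a hydroxyl on each ring (BF3·OEt2, AcOH, 90 °C) gives 1-[3-(3-acetyl-4-hydroxy-2,6-dimethoxyphenyl)-2,4-dihydroxy-6-methoxyphenyl]ethan-1-one F5. Claisen–Schmidt condensation with 4-(benzyloxy)benzaldehyde (KOH, EtOH) gives the bis[(E)-3-(4-benzyloxyphenyl)prop-2-enoyl] analogue of F5 (the bis-chalcone) F6. Catalytic I2 in DMSO at 130 °C then closes both pyranone rings by oxa-Michael addition and dehydrogenation; only the hydroxyl ortho to each enone can close, so the linkages are fixed as before, giving the 4',4'''-di-O-benzyl ether of 13 F7. BCl3 with C6HMe5 removes the benzyl groups and both peri methyl ethers, so this fallback comes back to the route at 14.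

Step 2 (hindered 1,2-addition to the quinone; risks are electron transfer and attack at the wrong carbonyl). The fallback sets out from 2 and replaces carbonyl addition by cross-coupling. Lithiation of 2 (n-BuLi) and quenching with I2 gives 2-iodo-5-methoxy-1,3-bis(methoxymethoxy)benzene F1. Separately, 3,5-dimethoxyphenol is silylated (iPr3SiCl, imidazole) to (3,5-dimethoxyphenoxy)tri(propan-2-yl)silane F2, lithiated between the two methoxy groups (n-BuLi, TMEDA) and transmetalated with ZnCl2 to chloro{2,6-dimethoxy-4-[tri(propan-2-yl)silyloxy]phenyl}zinc F3. Negishi coupling of F3 with F1 (Pd2(dba)3, RuPhos, THF, 70 °C) gives {3,5-dimethoxy-4-[4-methoxy-2,6-bis(methoxymethoxy)phenyl]phenoxy}tri(propan-2-yl)silane F4. Bu4NF removes the silyl group and the fallback comes back to the route at 6, which is taken on to 7 with HCl in MeOH as in step 3.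

Step 6 (selective cleavage on a poorly soluble free polyphenol). The fallback sets out from 13 and changes to a protect, demethylate, deprotect sequence. Ac2O in pyridine gives the 4',4''',7''-tri-O-acetate of 13 F8, which is soluble in CH2Cl2. BCl3 then cleaves only the two chelated peri methyl ethers to give the 4',4''',7''-tri-O-acetate of 14 F9. K2CO3 in MeOH at 0 °C removes the acetates, and the fallback comes back to the route at 14.

**Further compounds**
F1 | step 2 | 2-iodo-5-methoxy-1,3-bis(methoxymethoxy)benzene | COCOc1cc(OC)cc(OCOC)c1I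
F2 | step 2 | (3,5-dimethoxyphenoxy)tri(propan-2-yl)silane | COc1cc(OC)cc(O[Si](C(C)C)(C(C)C)C(C)C)c1
F3 | step 2 | chloro{2,6-dimethoxy-4-[tri(propan-2-yl)silyloxy]phenyl}zinc | COc1cc(O[Si](C(C)C)(C(C)C)C(C)C)cc(OC)c1[Zn]Cl
F4 | step 2 | {3,5-dimethoxy-4-[4-methoxy-2,6-bis(methoxymethoxy)phenyl]phenoxy}tri(propan-2-yl)silane | COCOc1cc(OC)cc(OCOC)c1-c1c(OC)cc(O[Si](C(C)C)(C(C)C)C(C)C)cc1OC
F5 | step 5 | 1-[3-(3-acetyl-4-hydroxy-2,6-dimethoxyphenyl)-2,4-dihydroxy-6-methoxyphenyl]ethan-1-one | CC(=O)c1c(O)cc(OC)c(-c2c(O)cc(OC)c(C(C)=O)c2O)c1OC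
F6 | step 5 | bis[(E)-3-(4-benzyloxyphenyl)prop-2-enoyl] analogue of F5 (bis-chalcone) | O=C(/C=C/c1ccc(OCc2ccccc2)cc1)c1c(O)cc(OC)c(-c2c(O)cc(OC)c(C(=O)/C=C/c3ccc(OCc4ccccc4)cc3)c2O)c1OC
F7 | step 5 | 4',4'''-di-O-benzyl ether of 13 | COc1cc2oc(-c3ccc(OCc4ccccc4)cc3)cc(=O)c2c(OC)c1-c1c(O)cc(OC)c2c(=O)cc(-c3ccc(OCc4ccccc4)cc3)oc12
F8 | step 6 | 4',4''',7''-tri-O-acetate of 13 | COc1cc2oc(-c3ccc(OC(C)=O)cc3)cc(=O)c2c(OC)c1-c1c(OC(C)=O)cc(OC)c2c(=O)cc(-c3ccc(OC(C)=O)cc3)oc12
F9 | step 6 | 4',4''',7''-tri-O-acetate of 14 | COc1cc2oc(-c3ccc(OC(C)=O)cc3)cc(=O)c2c(O)c1-c1c(OC(C)=O)cc(O)c2c(=O)cc(-c3ccc(OC(C)=O)cc3)oc12
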